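Assumption: the target (hordatine A, 2R,3R, trans) is isolated from the last step as its bis(trifluoroacetate) salt; the neutral form in the given SMILES is the compound meant.

## Retrosynthetic overview

1. The target comes from global acidolysis (four Boc groups, one aryl tert-butyl ether) of a bis-amide made by double amidation of a diacid with di-Boc-agmatine (from putrescine).
2. The diacid comes from saponification of a diester whose acrylate arm is installed by a Mizoroki–Heck reaction on a C5 bromide.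
3. Key disconnection: the C2–aryl bond and the C2 stereocentre are made by a new enantioselective dearomative 1,4-arylation of a 5-bromobenzofuran-3-carboxylate with an arylboronic acid; C3 is then equilibrated to trans.
4. Ring order: both benzene rings are bought; the furan ring is built first as an aromatic benzofuran (salicylaldehyde plus diazoacetate) and is dearomatised to the dihydrofuran in the key step.

## Route

Step 1
Reactants: 1 5-bromo-2-hydroxybenzaldehyde; 2 ethyl diazoacetate
Product: 4 ethyl 5-bromo-1-benzofuran-3-carboxylate, via cyclic hemiacetal 3 (not isolated)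
Conditions: HBF4·OEt2 (10 mol %), CH2Cl2, rt; then conc. H2SO4, rt
Reagents that add atoms: ethyl diazoacetate (2), CCOC(=O)C=[N+]=[N-]
Why: Acid-catalysed addition of the diazo ester to the aldehyde with 1,2-aryl shift and loss of N2 (Roskamp-type homologation) gives the α-formyl arylacetate, which the ortho phenol traps as hemiacetal 3 and which H2SO4 dehydrates to the aromatic benzofuran (cyclodehydration).

Step 2
Reactants: 4 ethyl 5-bromo-1-benzofuran-3-carboxylate; 5 (4-tert-butoxyphenyl)boronic acid
Product: 7 ethyl (2R,3R)-5-bromo-2-(4-tert-butoxyphenyl)-2,3-dihydro-1-benzofuran-3-carboxylate, via cis-(2R,3S) ester 6 (not isolated)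
Conditions: [RhCl(C2H4)2]2 (2.5 mol %), (S,S)-Ph-bod* [(1S,4S)-2,5-diphenylbicyclo[2.2.2]octa-2,5-diene] (5.5 mol %), 5 (2.5 equiv), KOH (0.3 equiv), 1,4-dioxane/H2O 10:1, 60 °C; then DBU (0.5 equiv), same pot, rt
Reagents that add atoms: (4-tert-butoxyphenyl)boronic acid (5), CC(C)(C)Oc1ccc(cc1)B(O)O
Why: Proposed new method: a rhodium/chiral-diene dearomative 1,4-arylation of an ester-activated benzofuran, whose closest known reaction type is the Hayashi–Miyaura asymmetric conjugate arylation of chromones, coumarins and enoates; the C2=C3 bond of 4 is only weakly aromatic and is polarised by the 3-ester into a β-aryloxy acrylate, so the aryl–rhodium species (monovalent rhodium, formed by transmetalation of 5 with Rh–OH) should insert it with aryl going to C2 and give an oxa-π-allyl rhodium enolate that cannot expel the ring oxygen (the C2–O1 bond lies in the ring plane, orthogonal to the enolate π system, the reverse of a 5-endo-trig closure) and is protonated by water to regenerate Rh–OH; the (S,S)-diene is predicted by the usual quadrant model for enone additions to deliver aryl to the face that gives 2R (the antipodal ligand is held in reserve should the sense be reversed), kinetic protonation anti to the new aryl gives cis ester 6, and DBU equilibrates only the enolisable C3 to the favoured trans (2R,3R) ester.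

Step 3
Reactants: 7 ethyl (2R,3R)-5-bromo-2-(4-tert-butoxyphenyl)-2,3-dihydro-1-benzofuran-3-carboxylate; 8 ethyl acrylate
Product: 9 ethyl (2R,3R)-2-(4-tert-butoxyphenyl)-5-[(E)-3-ethoxy-3-oxoprop-1-en-1-yl]-2,3-dihydro-1-benzofuran-3-carboxylate
Conditions: Pd(OAc)2 (5 mol %), P(o-tol)3 (10 mol %), Et3N (2 equiv), DMF, 100 °C
Reagents that add atoms: ethyl acrylate (8), C=CC(=O)OCC
Why: Mizoroki–Heck reaction (oxidative addition of the aryl bromide to zerovalent palladium, syn insertion, syn β-hydride elimination) gives the E-cinnamate, and the amine base can only push C3 toward the trans isomer already present while C2 is untouched.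

Step 4
Reactants: 9 ethyl (2R,3R)-2-(4-tert-butoxyphenyl)-5-[(E)-3-ethoxy-3-oxoprop-1-en-1-yl]-2,3-dihydro-1-benzofuran-3-carboxylate
Product: 10 (2R,3R)-2-(4-tert-butoxyphenyl)-5-[(E)-2-carboxyethenyl]-2,3-dihydro-1-benzofuran-3-carboxylic acid
Conditions: LiOH·H2O (5 equiv), THF/H2O 3:1, 0 °C to rt; then 1 M HCl to pH 3–4, 0 °C
Reagents that add atoms: lithium hydroxide (its hydroxide supplies the new carboxyl oxygens), [Li+].[OH-]
Why: Saponification (acyl–oxygen cleavage) frees both acids; with the phenol still masked no quinone methide ring-opening is possible, and C3 enolisation can only return the trans isomer because retro-oxa-Michael opening is a disfavoured reverse 5-endo-trig process.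

Step 5
Reactants: 11 butane-1,4-diamine; 12 N,N'-bis(tert-butoxycarbonyl)-1H-pyrazole-1-carboxamidine
Product: 13 N-(4-aminobutyl)-N',N''-bis(tert-butoxycarbonyl)guanidine (di-Boc-agmatine)
Conditions: 11 (5 equiv), CH2Cl2, rt
Reagents that add atoms: N,N'-bis(tert-butoxycarbonyl)-1H-pyrazole-1-carboxamidine (12), CC(C)(C)OC(=O)NC(=NC(=O)OC(C)(C)C)n1cccn1
Why: Amine guanidinylation by addition–elimination at the amidine carbon with pyrazole as leaving group, and the excess diamine suppresses double guanidinylation.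

Step 6
Reactants: 10 (2R,3R)-2-(4-tert-butoxyphenyl)-5-[(E)-2-carboxyethenyl]-2,3-dihydro-1-benzofuran-3-carboxylic acid; 13 N-(4-aminobutyl)-N',N''-bis(tert-butoxycarbonyl)guanidine
Product: 14 (2R,3R)-N-{4-[N',N''-bis(tert-butoxycarbonyl)guanidino]butyl}-5-[(E)-3-({4-[N',N''-bis(tert-butoxycarbonyl)guanidino]butyl}amino)-3-oxoprop-1-en-1-yl]-2-(4-tert-butoxyphenyl)-2,3-dihydro-1-benzofuran-3-carboxamide
Conditions: 13 (2.4 equiv), EDC·HCl (2.6 equiv), HOBt (2.6 equiv), iPr2NEt (3 equiv), DMF, 0 °C to rt
Reagents that add atoms: N-(4-aminobutyl)-N',N''-bis(tert-butoxycarbonyl)guanidine (13), CC(C)(C)OC(=O)NC(=NC(=O)OC(C)(C)C)NCCCCN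
Why: Carbodiimide/HOBt amide coupling at both carboxyl groups; C2 is fixed because the phenol is masked, so any C3 epimerisation of the active ester leads back to the favoured trans amide and not to the enantiomer.

Step 7
Reactants: 14 (2R,3R)-N-{4-[N',N''-bis(tert-butoxycarbonyl)guanidino]butyl}-5-[(E)-3-({4-[N',N''-bis(tert-butoxycarbonyl)guanidino]butyl}amino)-3-oxoprop-1-en-1-yl]-2-(4-tert-butoxyphenyl)-2,3-dihydro-1-benzofuran-3-carboxamide
Product: 15 hordatine A, (2R,3R)-N-(4-guanidinobutyl)-5-{(E)-3-[(4-guanidinobutyl)amino]-3-oxoprop-1-en-1-yl}-2-(4-hydroxyphenyl)-2,3-dihydro-1-benzofuran-3-carboxamide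
Conditions: TFA/CH2Cl2 1:1, H2O (2 vol %), 0 °C to rt, slow N2 sweep
Reagents that add atoms: none
Why: Acidolysis (loss of tert-butyl cation, then decarboxylation) removes the four Boc groups and the aryl tert-butyl ether in one operation; silane and arene scavengers are left out because they would trap the reversibly ionised C2 benzylic ether, and since C3 does not enolise in acid any C2 ionisation recloses to the same trans isomer.

## Compound list

1 | 5-bromo-2-hydroxybenzaldehyde | O=Cc1cc(Br)ccc1O | starting material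
2 | ethyl diazoacetate | CCOC(=O)C=[N+]=[N-] | starting material
3 | ethyl 5-bromo-2-hydroxy-2,3-dihydro-1-benzofuran-3-carboxylate (cyclic hemiacetal, diastereomer mixture) | CCOC(=O)C1C(O)Oc2ccc(Br)cc12 | intermediate
4 | ethyl 5-bromo-1-benzofuran-3-carboxylate | CCOC(=O)c1coc2ccc(Br)cc12 | intermediate
5 | (4-tert-butoxyphenyl)boronic acid | CC(C)(C)Oc1ccc(cc1)B(O)O | starting material
6 | ethyl (2R,3S)-5-bromo-2-(4-tert-butoxyphenyl)-2,3-dihydro-1-benzofuran-3-carboxylate (cis) | Brc1ccc2c(c1)[C@H](C(=O)OCC)[C@H](c1ccc(OC(C)(C)C)cc1)O2 | intermediate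
7 | ethyl (2R,3R)-5-bromo-2-(4-tert-butoxyphenyl)-2,3-dihydro-1-benzofuran-3-carboxylate (trans) | Brc1ccc2c(c1)[C@@H](C(=O)OCC)[C@H](c1ccc(OC(C)(C)C)cc1)O2 | intermediate
8 | ethyl acrylate | C=CC(=O)OCC | starting material
9 | ethyl (2R,3R)-2-(4-tert-butoxyphenyl)-5-[(E)-3-ethoxy-3-oxoprop-1-en-1-yl]-2,3-dihydro-1-benzofuran-3-carboxylate | CCOC(=O)/C=C/c1ccc2c(c1)[C@@H](C(=O)OCC)[C@H](c1ccc(OC(C)(C)C)cc1)O2 | intermediate
10 | (2R,3R)-2-(4-tert-butoxyphenyl)-5-[(E)-2-carboxyethenyl]-2,3-dihydro-1-benzofuran-3-carboxylic acid | OC(=O)/C=C/c1ccc2c(c1)[C@@H](C(=O)O)[C@H](c1ccc(OC(C)(C)C)cc1)O2 | intermediate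
11 | butane-1,4-diamine | NCCCCN | starting material
12 | N,N'-bis(tert-butoxycarbonyl)-1H-pyrazole-1-carboxamidine | CC(C)(C)OC(=O)NC(=NC(=O)OC(C)(C)C)n1cccn1 | starting material
13 | N-(4-aminobutyl)-N',N''-bis(tert-butoxycarbonyl)guanidine | CC(C)(C)OC(=O)NC(=NC(=O)OC(C)(C)C)NCCCCN | intermediate
14 | tetra-Boc O-tert-butyl hordatine A (full name in step 6) | CC(C)(C)OC(=O)NC(=NC(=O)OC(C)(C)C)NCCCCNC(=O)/C=C/c1ccc2c(c1)[C@@H](C(=O)NCCCCNC(=NC(=O)OC(C)(C)C)NC(=O)OC(C)(C)C)[C@H](c1ccc(OC(C)(C)C)cc1)O2 | intermediate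
15 | hordatine A, (2R,3R) | NC(N)=NCCCCNC(=O)/C=C/c1ccc2c(c1)[C@@H](C(=O)NCCCCN=C(N)N)[C@H](c1ccc(O)cc1)O2 | target

## Step count and risks

Total step count: 7. Longest linear sequence: 6 (steps 1, 2, 3, 4, 6, 7); step 5 is a one-step side branch.

The three steps most likely to fail:

**Step 2 (the proposed new dearomative arylation).** The ester-activated benzofuran may be too poor an acceptor, or the facial selectivity may be low. The fallback uses known chemistry only; it sets out from 1 (with 2) and comes back to the route at 6, and from there at 7. Mitsunobu etherification of 1 with 4-tert-butoxybenzyl alcohol (PPh3, DIAD, THF, 0 °C to rt) gives 5-bromo-2-[(4-tert-butoxyphenyl)methoxy]benzaldehyde F1. Lewis-acid-catalysed reaction of this aldehyde with ethyl diazoacetate 2 ([(C5H5)Fe(CO)2(THF)]BF4, 10 mol %, CH2Cl2, 0 °C, chosen to spare the two acid-labile ethers) proceeds with 1,2-aryl shift to give ethyl 2-{5-bromo-2-[(4-tert-butoxyphenyl)methoxy]phenyl}-3-hydroxyprop-2-enoate F2. Deformylative Regitz diazo transfer (4-acetamidobenzenesulfonyl azide, Et3N, MeCN, rt) gives ethyl 2-{5-bromo-2-[(4-tert-butoxyphenyl)methoxy]phenyl}-2-diazoacetate F3. Rh2(S-PTTL)4, dirhodium tetrakis[N-phthaloyl-(S)-tert-leucinate] (divalent rhodium, 1 mol %, toluene, −60 °C), then effects enantioselective intramolecular 1,5 C–H insertion of the rhodium carbene into the benzylic O–CH2 group. This reaction class is known to give cis-2-aryl-2,3-dihydrobenzofuran-3-carboxylates in high ee; the S catalyst is taken as the one leading to the 2R series, with the R catalyst as the alternative if the sense is opposite. The product is cis ester 6, isolated here, and DBU in toluene at rt converts it to 7.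

**Step 4 (saponification).** Hydroxide could open the dihydrofuran ring by retro-oxa-Michael reaction, which would destroy C2. The fallback avoids hydroxide; it sets out from 9 and comes back at 10. Neutral transesterification of 9 with 2-(trimethylsilyl)ethanol (ClBu2SnOSnBu2OH, 5 mol %, toluene, reflux, ethanol distilled off) gives 2-(trimethylsilyl)ethyl (2R,3R)-2-(4-tert-butoxyphenyl)-5-{(E)-3-oxo-3-[2-(trimethylsilyl)ethoxy]prop-1-en-1-yl}-2,3-dihydro-1-benzofuran-3-carboxylate F4. Fluoride-induced fragmentation of both silylethyl esters (TBAF, THF, 0 °C, mild acidic work-up) then gives 10.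

**Step 7 (global acidolysis).** The long acid exposure needed for four guanidine carbamates may damage the acid-labile C2 benzylic aryl ether or tert-butylate the phenol. The fallback moves guanidine formation to the end; it sets out from 10 and comes back at 15. Coupling of 10 with tert-butyl (4-aminobutyl)carbamate (EDC·HCl, HOBt, iPr2NEt, DMF) gives tert-butyl N-{4-[(2R,3R)-5-[(E)-3-({4-[(tert-butoxycarbonyl)amino]butyl}amino)-3-oxoprop-1-en-1-yl]-2-(4-tert-butoxyphenyl)-2,3-dihydro-1-benzofuran-3-carboxamido]butyl}carbamate F5. A short TFA/CH2Cl2 treatment (0 °C, under 1 h; amine Boc groups and the aryl tert-butyl ether cleave quickly) gives (2R,3R)-N-(4-aminobutyl)-5-{(E)-3-[(4-aminobutyl)amino]-3-oxoprop-1-en-1-yl}-2-(4-hydroxyphenyl)-2,3-dihydro-1-benzofuran-3-carboxamide F6. Guanidinylation of both primary amines with 1H-pyrazole-1-carboxamidine hydrochloride (iPr2NEt, DMF, rt) gives 15.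

## Further compounds

F1 | step 2 | 5-bromo-2-[(4-tert-butoxyphenyl)methoxy]benzaldehyde | O=Cc1cc(Br)ccc1OCc1ccc(OC(C)(C)C)cc1
F2 | step 2 | ethyl 2-{5-bromo-2-[(4-tert-butoxyphenyl)methoxy]phenyl}-3-hydroxyprop-2-enoate | CCOC(=O)C(=CO)c1cc(Br)ccc1OCc1ccc(OC(C)(C)C)cc1
F3 | step 2 | ethyl 2-{5-bromo-2-[(4-tert-butoxyphenyl)methoxy]phenyl}-2-diazoacetate | CCOC(=O)C(=[N+]=[N-])c1cc(Br)ccc1OCc1ccc(OC(C)(C)C)cc1
F4 | step 4 | 2-(trimethylsilyl)ethyl (2R,3R)-2-(4-tert-butoxyphenyl)-5-{(E)-3-oxo-3-[2-(trimethylsilyl)ethoxy]prop-1-en-1-yl}-2,3-dihydro-1-benzofuran-3-carboxylate | C[Si](C)(C)CCOC(=O)/C=C/c1ccc2c(c1)[C@@H](C(=O)OCC[Si](C)(C)C)[C@H](c1ccc(OC(C)(C)C)cc1)O2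
F5 | step 7 | tert-butyl N-{4-[(2R,3R)-5-[(E)-3-({4-[(tert-butoxycarbonyl)amino]butyl}amino)-3-oxoprop-1-en-1-yl]-2-(4-tert-butoxyphenyl)-2,3-dihydro-1-benzofuran-3-carboxamido]butyl}carbamate | CC(C)(C)OC(=O)NCCCCNC(=O)/C=C/c1ccc2c(c1)[C@@H](C(=O)NCCCCNC(=O)OC(C)(C)C)[C@H](c1ccc(OC(C)(C)C)cc1)O2
F6 | step 7 | (2R,3R)-N-(4-aminobutyl)-5-{(E)-3-[(4-aminobutyl)amino]-3-oxoprop-1-en-1-yl}-2-(4-hydroxyphenyl)-2,3-dihydro-1-benzofuran-3-carboxamide | NCCCCNC(=O)/C=C/c1ccc2c(c1)[C@@H](C(=O)NCCCCN)[C@H](c1ccc(O)cc1)O2
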